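## The problem

The target is a C25 terpenoid on a labdane bicycle. Labdane numbering is used throughout: ring A = C1–C5 and C10, ring B = C5–C10, C18 (α) and C19 (β) on C4, C20 on C10, C17 on C8, C11 onward on C9, C16 the methyl on C13; the butenolide atoms are C2′–C5′, with C5′ bonded to C15. A "pentanorlabdane" below is the decalin with C11 and C17–C20 only.

The rings form a trans-fused decalin carrying a 4α-hydroxymethyl, a 4β-methyl, an equatorial 6α-hydroxyl, a 10β-methyl and an exocyclic C8=C17 methylene. C9 bears a β-oriented chain C11–C12–C13(Me)=C14–C15(OH) that ends in a 4-methylbutenolide. Five stereocentres lie in the bicycle (4R,5R,6S,9S,10R) and two in the chain (15S,5′S, threo); C13=C14 is E.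

The quaternary centres C4 and C10 flank C5 and cannot be corrected later, so their relative configuration must be fixed when the skeleton is made. Once they are in place, the two β-methyl groups shield one face of ring B, and C5, C6 and C9 can be set by additions to the α face. The chain stereocentres are six bonds from C9 and get no guidance from the bicycle, so they need reagent control, and the trisubstituted alkene needs a geometry-defined building block.

The butenolide (acidic C5′–H next to a potential leaving group on C15, Michael acceptor), the allylic C15 alcohol and the acid-labile exocyclic alkene do not tolerate strong base, strong acid or dissolving metals and should appear late.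

The opening for a short synthesis is that C18 on C4 and C9 on C10 stand cis-1,3 across C5 on the α face of ring A, and C9 carries C11. An ester from O18 to a C11 carboxyl is therefore a four-atom tether that can hold a C8≡C9 triple bond under C10 of a ring A diene (C10=C5–C6=C7) from that face only.

## Retrosynthesis

**C15–C5′.** The last carbon–carbon bond cut is C15–C5′. A vinylogous Mukaiyama aldol addition of silyloxyfuran 29 to enal 27 makes this bond, both chain stereocentres and the finished butenolide in one operation, so the base-sensitive ring never has to pass through a coupling or redox step. Only two triethylsilyl ethers then separate 31 from target 32. The neighbouring cuts (C12–C13 with a butenolide-bearing partner, or C14–C15 by adding an alkenyl metal to an α-alkoxy aldehyde) either expose the butenolide to base or need three more steps to close it. The forward step must give the threo adduct by attack on the Re face of the aldehyde under catalyst control.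

**C9–H and C8=C17.** Enal 27 comes from ester 25 through alcohol 26. The exocyclic alkene and the C9 hydrogen of 25 are traced to the tetrasubstituted C8=C9 alkene of allylic carbonate 24, made from alcohol 23. This is preferred to carrying an 8(17)-alkene through the route, where it would compete in every hydroboration, and to methylenating a hindered 8-ketone beside an epimerisable C9. The precursor has one stereocentre fewer and an inert alkene. The forward hydrogenolysis must deliver hydride to the more substituted allyl terminus and from the α face.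

**C12–C13.** Alcohol 23 is cut into dienol 19 and enol triflate 21 (from methyl acetoacetate 20). The E geometry of C13=C14 is stored in 21 and transferred by an alkyl–alkenyl Suzuki coupling of borane 22. The alternative, alkylating a C11 sulfone with an allylic bromide and then desulfonylating, costs about four steps and uses reductants that threaten the allylic C–O bonds. The forward step needs hydroboration of the vinyl group only.

**C11=C12 and O17–C11.** The vinyl group and the free C17 hydroxyl of 19 are the two halves of a butenolide. Reduction of 17 to lactol 18 and Wittig methylenation convert the C11 carbonyl into C11=C12 and release O17 as the only free hydroxyl, which is what the later carbonate needs. No separate protection of O11 or O17 is required.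

**C5–H and C6–O.** Silyl ether 17 comes from diol 16, and C5 and C6 of 16 are cut back to the C5=C6 alkene of butenolide 15. Hydroboration must occur on the α face and before any other nucleophilic alkene exists, hence at this stage.

**Acyl shift.** Butenolide 15 is the translactonisation isomer of bridged lactone 13: freeing O17 (alcohol 14) lets it take over the C11 acyl group and release O18. One step differentiates O11, O17 and O18 and relieves the strain of the bridged ring.

**C9–C10 and C7–C8 (key cut).** Lactone 13 is opened by a retro-[4+2] to ester 12, a monocyclic diene with one stereocentre. Against a polyene cyclisation, this cut places oxygen on C18 and C17 and a handle at C6 from the start. Against an intermolecular cycloaddition, the tether enforces both the orientation of the dienophile and the face of C10 that is attacked. The forward reaction must form a quaternary centre at a fully substituted diene terminus through a seven-membered bridged ring.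

**Ester and ring A.** Ester 12 comes from dienol 11 and acid 3 (from propargyl alcohol 1 via silyl ether 2). Dienol 11 comes from silyl ether 10, made by Stille coupling of enol triflate 8 with stannane 9. Triflate 8 goes back through ketones 7 and 6 to silyl enol ether 5 and 2,6-dimethylcyclohexanone 4. The single stereocentre (C4) is set by a catalytic asymmetric hydroxymethylation of 5.

## Roads not taken

**Alternative 1: silicon-tethered C–H oxidation at C18.** The cut is the C18–O bond. The bicycle would come from larixol A1, whose chain and C8 methylene are degraded and masked to give the 6-O-diethylhydrosilyl ether A2. The key step is a rhodium-catalysed dehydrogenative silylation ([Rh(cod)Cl]2, Xantphos, norbornene) that closes the oxasilinane A3, later oxidised to the C18 alcohol.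
- Merits: all five ring stereocentres come from the chiral pool, and the equatorial 6α-oxygen lies closest to the equatorial 4α-methyl, so site selectivity is plausible.
- Weak points: three δ-methyl groups (C18, C19, C20) compete; the route depends on a natural product of limited supply; the chain and the C8 methylene must be removed and rebuilt, including re-methylenation at hindered C8 next to epimerisable C9 and an olefination at C13 of uncertain E selectivity. The chain stereocentres remain unsolved.
- Comparison: for the bicycle this road is shorter and stereochemically safer than the chosen one. The chosen plan offers independence from supply, access to either enantiomer and to C4 analogues, oxygen on C18 from the first step, and an E-alkene taken from a geometry-pure triflate.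

**Alternative 2: methylalumination, then chelation-controlled addition.** The cuts are C13–CH3 and C14–C15. Decalin alkyne A4 undergoes Cp2ZrCl2-catalysed addition of Me3Al, and the E-alkenylalane adds to α-alkoxy aldehyde A5 to give A6.
- Merits: E geometry from syn carbometalation, and C15 set by substrate control from a small chiral aldehyde, not by a catalyst acting far from any other stereocentre.
- Weak points: A5 is an α-alkoxy β,γ-unsaturated aldehyde prone to racemisation and conjugation; chelation control with a Lewis-acidic alkenylalane is uncertain; three further steps are needed to close the butenolide (ether cleavage, acrylation, ring-closing metathesis with the second-generation Grubbs catalyst beside an exocyclic methylene). The road does not say how the bicycle is made.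
- Comparison: for control of C15 and C5′ this road is at least as good as the chosen aldol step, and probably more predictable. The chosen plan offers two steps from enal 27 to the complete ring and, above all, a solution for the decalin. The ideas are compatible: the fallback for step 23 uses the same auxiliary-based logic.

**Alternative 3: siloxy-vinylallene intramolecular Diels–Alder.** The cuts are C5–C10 and C8–C9. Heating the acyclic enal A7 would close both rings to A8.
- Merits: both rings and C5, C9 and C10 in one step; the C6 oxygen, the exocyclic methylene and a C11 aldehyde arrive in the right places.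
- Weak points: the only control element is the C4 centre in the tether, whose methyl and silyloxymethyl groups differ little, so facial selectivity relative to C4 should be modest. Ring fusion and C9 depend on endo/exo preference; the dienophile is a β,β-disubstituted enal that must form a quaternary carbon beside an acid-sensitive diene. The resulting C6 carbonyl must be reduced to the equatorial alcohol against the usual hydride preference, and A7 is itself laborious.
- Comparison: this road builds more in its key step and would save the hydrogenolysis and lactol steps used here. The chosen plan offers tether-enforced facial and regiocontrol at C10, stereocentres C5, C6 and C9 set one at a time by α-face additions on a rigid frame, and a precursor with one ring and one stereocentre.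

Key step: step 10

Assumption: the sense of induction of the chiral catalysts in steps 4 and 23 is assigned by analogy with simpler substrates; if a model reaction shows the opposite sense, the enantiomeric ligand is used and nothing else changes.

## Route

Step 1
Reactants: 1 prop-2-yn-1-ol
Product: 2 tert-butyldimethyl(prop-2-yn-1-yloxy)silane
Conditions: TBSCl, imidazole, CH2Cl2, 0 °C → rt
Reagents that add atoms: tert-butyldimethylsilyl chloride, CC(C)(C)[Si](C)(C)Cl
Why: Standard silylation of a primary alcohol; the ether must survive acetylide formation and the heat of step 10.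

Step 2
Reactants: 2 tert-butyldimethyl(prop-2-yn-1-yloxy)silane
Product: 3 4-(tert-butyldimethylsilyloxy)but-2-ynoic acid
Conditions: n-BuLi, THF, −78 °C; CO2; 1 M HCl to pH 3, 0 °C
Reagents that add atoms: carbon dioxide, O=C=O
Why: Carboxylation of a lithium acetylide; the acid supplies C8, C9, C11 and C17 with the C17 oxygen in place.

Step 3
Reactants: 4 2,6-dimethylcyclohexan-1-one
Product: 5 (2,6-dimethylcyclohex-1-en-1-yl)oxytrimethylsilane (racemic)
Conditions: LiN(i-Pr)2, THF, −78 → 0 °C; Me3SiCl, −78 °C → rt
Reagents that add atoms: chlorotrimethylsilane, C[Si](C)(C)Cl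
Why: O-silylation of the lithium enolate; both α-carbons are equivalent, so only one enol ether can form.

Step 4
Reactants: 5 (2,6-dimethylcyclohex-1-en-1-yl)oxytrimethylsilane
Product: 6 (2S)-2-(hydroxymethyl)-2,6-dimethylcyclohexan-1-one (C6 epimers)
Conditions: aq. HCHO, Sc(OTf)3 (10 mol%), (R,R)-6,6′-bis(1-hydroxy-2,2-dimethylpropyl)-2,2′-bipyridine (12 mol%), DME/H2O 9:1, −20 °C
Reagents that add atoms: formaldehyde, C=O
Why: Aqueous Mukaiyama-type hydroxymethylation of a silicon enolate by the chiral scandium–bipyridine complex, which selects one face of the tetrasubstituted enol ether and so sets the quaternary carbon (labdane C4). The C6 methyl centre is a mixture and is erased in step 6.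

Step 5
Reactants: 6 (2S)-2-(hydroxymethyl)-2,6-dimethylcyclohexan-1-one
Product: 7 (2S)-2-[(tert-butyldimethylsilyloxy)methyl]-2,6-dimethylcyclohexan-1-one (C6 epimers)
Conditions: TBSCl, imidazole, DMF, rt
Reagents that add atoms: tert-butyldimethylsilyl chloride, CC(C)(C)[Si](C)(C)Cl
Why: Silylation blocks retro-aldol loss of formaldehyde under the basic conditions of step 6.

Step 6
Reactants: 7 (2S)-2-[(tert-butyldimethylsilyloxy)methyl]-2,6-dimethylcyclohexan-1-one
Product: 8 (6S)-6-[(tert-butyldimethylsilyloxy)methyl]-2,6-dimethylcyclohex-1-en-1-yl trifluoromethanesulfonate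
Conditions: KN(SiMe3)2, THF, −78 → 0 °C; PhNTf2, −78 °C → rt
Reagents that add atoms: N-phenylbis(trifluoromethanesulfonimide), O=S(=O)(N(c1ccccc1)S(=O)(=O)C(F)(F)F)C(F)(F)F
Why: Only the C6 hydrogen is enolisable; O-triflation of the potassium enolate gives the tetrasubstituted enol triflate (future C5=C10).

Step 7
Reactants: 8 (6S)-6-[(tert-butyldimethylsilyloxy)methyl]-2,6-dimethylcyclohex-1-en-1-yl trifluoromethanesulfonate; 9 tributyl(vinyl)stannane
Product: 10 tert-butyl{[(1R)-1,3-dimethyl-2-vinylcyclohex-2-en-1-yl]methoxy}dimethylsilane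
Conditions: Pd(PPh3)4 (5 mol%), LiCl (3 equiv), THF, reflux
Reagents that add atoms: none
Why: Stille coupling of a hindered enol triflate with a vinylstannane, in the presence of LiCl as is usual for triflates; it installs C6 and C7 of the diene.

Step 8
Reactants: 10 tert-butyl{[(1R)-1,3-dimethyl-2-vinylcyclohex-2-en-1-yl]methoxy}dimethylsilane
Product: 11 [(1R)-1,3-dimethyl-2-vinylcyclohex-2-en-1-yl]methanol
Conditions: Bu4NF, THF, 0 °C → rt
Reagents that add atoms: none
Why: Fluoride cleavage of the silyl ether frees O18 for the tether.

Step 9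
Reactants: 11 [(1R)-1,3-dimethyl-2-vinylcyclohex-2-en-1-yl]methanol; 3 4-(tert-butyldimethylsilyloxy)but-2-ynoic acid
Product: 12 [(1R)-1,3-dimethyl-2-vinylcyclohex-2-en-1-yl]methyl 4-(tert-butyldimethylsilyloxy)but-2-ynoate
Conditions: DCC, DMAP (cat.), CH2Cl2, −20 → 0 °C
Reagents that add atoms: none
Why: Steglich esterification; low temperature and catalytic DMAP limit conjugate addition to the ynoate.

Step 10
Reactants: 12 [(1R)-1,3-dimethyl-2-vinylcyclohex-2-en-1-yl]methyl 4-(tert-butyldimethylsilyloxy)but-2-ynoate
Product: 13 (4R,10S)-17-(tert-butyldimethylsilyloxy)-12,13,14,15,16-pentanorlabda-5,8-dien-11,18-olide (seven-membered lactone C4–C18–O–C11–C9–C10–C5 bridging the α face)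
Conditions: 1,2-dichlorobenzene (0.01 M), BHT (cat.), 190 °C, sealed tube
Reagents that add atoms: none
Why: Proposed new method: on heating, the s-cis diene (C10=C5–C6=C7) and the ynoate (C8≡C9) should combine in a concerted, asynchronous [4+2] cycloaddition that forms C9–C10 and C7–C8; the closest known reactions are type 2 intramolecular Diels–Alder reactions of ester-tethered dienophiles giving bridgehead-alkene lactones, and thermal additions of alkynoates to 1,3,3-trimethyl-2-vinylcyclohexene-type dienes, but not their combination at a ring-embedded, fully substituted diene terminus. Ring B closes as the six-membered ring of the cycloaddition itself, a cyclohexa-1,4-diene with C5=C6 and C8=C9. The seven-membered lactone closes through the same C9–C10 bond in the meta (bicyclo[4.3.1]) mode that a four-atom tether on the internal diene carbon enforces; the para mode would need an eight-membered bridged ring. The only new stereocentre, C10, is controlled by C4, because the ester chain can bring C9 to C10 only on the face of ring A that carries C18, which places C20 cis to C19. The same tether fixes the regiochemistry (C9 to C10, C8 to C7), and since C5 and C9 stay sp2, ring A can take the chair with C18 and C9 diaxial that the short bridge demands. The step needs cycloaddition to outrun [1,5]-hydrogen shift in the cisoid diene and polymerisation; high dilution, a radical inhibitor and the strongly exothermic loss of an alkyne π bond favour it. The fully substituted terminus and the need for the s-cis ester conformer make the reaction slow, hence 190 °C.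

Step 11
Reactants: 13 (4R,10S)-17-(tert-butyldimethylsilyloxy)-12,13,14,15,16-pentanorlabda-5,8-dien-11,18-olide
Product: 15 (4R,10S)-18-hydroxy-12,13,14,15,16-pentanorlabda-5,8-dien-11,17-olide (butenolide on C8=C9: C11 carbonyl on C9 and ring oxygen on C17), via 17-hydroxy bridged lactone 14 (not isolated)
Conditions: Bu4NF, AcOH (1:1), THF, 0 °C → rt
Reagents that add atoms: none
Why: Desilylation followed by translactonisation: the freed O17 lies cis to the lactone carbonyl across C8=C9 and takes over the acyl group, which opens the strained bridged ring and lets ring A relax to its normal chair. The acetic acid buffer avoids deprotonation of the doubly allylic C7.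

Step 12
Reactants: 15 (4R,10S)-18-hydroxy-12,13,14,15,16-pentanorlabda-5,8-dien-11,17-olide
Product: 16 (4R,5R,6S,10S)-6α,18-dihydroxy-12,13,14,15,16-pentanorlabd-8-en-11,17-olide (5α-H)
Conditions: BH3·THF (4 equiv), THF, 0 °C → rt; then 30% H2O2, 3 M aq. NaOAc, 0 °C → rt
Reagents that add atoms: hydrogen peroxide, OO
Why: Hydroboration–oxidation: borane should add syn to the electron-rich C5=C6 from the α face, away from the axial C19 and C20 methyl groups (as in Δ5-steroids), with boron on C6 and hydrogen on C5, giving the trans fusion and the equatorial 6α-alcohol. The electron-poor tetrasubstituted butenolide alkene is inert, and buffered peroxide spares the lactone.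

Step 13
Reactants: 16 (4R,5R,6S,10S)-6α,18-dihydroxy-12,13,14,15,16-pentanorlabd-8-en-11,17-olide
Product: 17 6α,18-bis(triethylsilyloxy)-12,13,14,15,16-pentanorlabd-8-en-11,17-olide
Conditions: Et3SiOTf, 2,6-lutidine, CH2Cl2, −78 → 0 °C
Reagents that add atoms: triethylsilyl trifluoromethanesulfonate, CC[Si](CC)(CC)OS(=O)(=O)C(F)(F)F
Why: Silyl triflate protects both the neopentyl and the hindered secondary hydroxyl; triethylsilyl ethers last to the end and are removed together in step 24.

Step 14
Reactants: 17 6α,18-bis(triethylsilyloxy)-12,13,14,15,16-pentanorlabd-8-en-11,17-olide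
Product: 18 6α,18-bis(triethylsilyloxy)-11,17-epoxy-12,13,14,15,16-pentanorlabd-8-en-11-ol (lactol as a mixture of anomers)
Conditions: i-Bu2AlH (1.2 equiv), CH2Cl2, −78 °C; aq. potassium sodium tartrate
Reagents that add atoms: none
Why: Partial reduction of a butenolide stops at the aluminium hemiacetal at −78 °C; the lactol is used crude to avoid dehydration to the furan.

Step 15
Reactants: 18 6α,18-bis(triethylsilyloxy)-11,17-epoxy-12,13,14,15,16-pentanorlabd-8-en-11-ol
Product: 19 6α,18-bis(triethylsilyloxy)-13,14,15,16-tetranorlabda-8,11-dien-17-ol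
Conditions: Ph3PCH3Br, KOt-Bu, THF, 0 °C → rt
Reagents that add atoms: methyltriphenylphosphonium bromide, C[P+](c1ccccc1)(c1ccccc1)c1ccccc1.[Br-]
Why: Wittig methylenation of the hydroxy-enal tautomer of the lactol; C11 becomes the vinyl carbon and O17 is left as the only free hydroxyl.

Step 16
Reactants: 20 methyl 3-oxobutanoate
Product: 21 methyl (2E)-3-(trifluoromethanesulfonyloxy)but-2-enoate
Conditions: Tf2O, aq. Me4NOH, hexanes, 5 °C → rt
Reagents that add atoms: trifluoromethanesulfonic anhydride, O=S(=O)(OS(=O)(=O)C(F)(F)F)C(F)(F)F
Why: Enol triflation of an acetoacetate under non-chelating (tetramethylammonium enolate) conditions gives the E enol triflate, which carries the geometry of C13=C14.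

Step 17
Reactants: 19 6α,18-bis(triethylsilyloxy)-13,14,15,16-tetranorlabda-8,11-dien-17-ol; 21 methyl (2E)-3-(trifluoromethanesulfonyloxy)but-2-enoate
Product: 23 methyl (13E)-17-hydroxy-6α,18-bis(triethylsilyloxy)labda-8,13-dien-15-oate, via C12 9-BBN borane 22 (not isolated)
Conditions: 9-BBN (3 equiv), THF, 0 °C → rt; then 21, Pd(dppf)Cl2 (5 mol%), AsPh3 (10 mol%), 3 M aq. K3PO4, DMF, rt
Reagents that add atoms: none
Why: 9-BBN adds to the terminal carbon of the monosubstituted vinyl group only, the tetrasubstituted alkene being inert; the B-alkyl Suzuki–Miyaura coupling then proceeds with retention of the triflate geometry and gives the 13E alkene. The O17 borinate is hydrolysed on work-up.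

Step 18
Reactants: 23 methyl (13E)-17-hydroxy-6α,18-bis(triethylsilyloxy)labda-8,13-dien-15-oate
Product: 24 methyl (13E)-17-(methoxycarbonyloxy)-6α,18-bis(triethylsilyloxy)labda-8,13-dien-15-oate
Conditions: ClCO2Me, pyridine, DMAP (cat.), CH2Cl2, 0 °C
Reagents that add atoms: methyl chloroformate, COC(=O)Cl
Why: Acylation of the only free hydroxyl turns O17 into a leaving group for palladium.

Step 19
Reactants: 24 methyl (13E)-17-(methoxycarbonyloxy)-6α,18-bis(triethylsilyloxy)labda-8,13-dien-15-oate
Product: 25 methyl (13E)-6α,18-bis(triethylsilyloxy)labda-8(17),13-dien-15-oate (9α-H)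
Conditions: Pd(OAc)2 (5 mol%), n-Bu3P (20 mol%), HCO2H, Et3N, THF, 50 °C
Reagents that add atoms: none
Why: Tsuji formate hydrogenolysis: zerovalent palladium should ionise the allylic carbonate on the α face, anti to the C20 methyl; the bound formate loses CO2 and hydride passes from palladium to the more substituted terminus C9 on that same face. This sets 9α-H and moves the alkene to C8=C17; n-Bu3P is the ligand that favours the less substituted alkene.

Step 20
Reactants: 25 methyl (13E)-6α,18-bis(triethylsilyloxy)labda-8(17),13-dien-15-oate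
Product: 26 (13E)-6α,18-bis(triethylsilyloxy)labda-8(17),13-dien-15-ol
Conditions: i-Bu2AlH (2.5 equiv), CH2Cl2, −78 °C
Reagents that add atoms: none
Why: 1,2-Reduction of the enoate to the allylic alcohol; silyl ethers and both alkenes are inert.

Step 21
Reactants: 26 (13E)-6α,18-bis(triethylsilyloxy)labda-8(17),13-dien-15-ol
Product: 27 (13E)-6α,18-bis(triethylsilyloxy)labda-8(17),13-dien-15-al
Conditions: MnO2, CH2Cl2, rt
Reagents that add atoms: none
Why: Selective allylic oxidation to the enal without loss of the E geometry.

Step 22
Reactants: 28 4-methylfuran-2(5H)-one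
Product: 29 trimethyl[(4-methylfuran-2-yl)oxy]silane
Conditions: Me3SiOTf, Et3N, CH2Cl2, 0 °C
Reagents that add atoms: trimethylsilyl trifluoromethanesulfonate, C[Si](C)(C)OS(=O)(=O)C(F)(F)F
Why: Soft enolisation and O-silylation of the butenolide give the 2-silyloxyfuran, used directly.

Step 23
Reactants: 27 (13E)-6α,18-bis(triethylsilyloxy)labda-8(17),13-dien-15-al; 29 trimethyl[(4-methylfuran-2-yl)oxy]silane
Product: 31 (5S)-5-[(1S,2E)-1-hydroxy-3-methyl-5-(labdane C9 decalin unit bearing 6α,18-bis(triethylsilyloxy) and 8(17)-ene)pent-2-en-1-yl]-4-methylfuran-2(5H)-one (the 6,18-bis(triethylsilyl) ether of the target), via 15-O-trimethylsilyl ether 30 (not isolated)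
Conditions: Ti(O-i-Pr)4 (20 mol%), (R)-BINOL (20 mol%), Et2O, −20 °C; then aq. citric acid, THF, 0 °C
Reagents that add atoms: none
Why: Vinylogous Mukaiyama aldol addition: the chiral titanium BINOLate activates the aldehyde and should expose its Re face to C5 of the silyloxyfuran, setting C15 as S. Lewis-acid-promoted additions of 2-silyloxyfurans favour the threo (like) adduct, which sets C5′ as S; 1,4-addition is blocked by the β,β-disubstituted enal. Mild acid removes only the O15 trimethylsilyl group.

Step 24
Reactants: 31 6,18-bis(triethylsilyl) ether of the target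
Product: 32 (5S)-5-[(1S,2E)-1-hydroxy-5-[(1S,4S,4aR,5R,8aR)-4-hydroxy-5-(hydroxymethyl)-5,8a-dimethyl-2-methylidenedecahydronaphthalen-1-yl]-3-methylpent-2-en-1-yl]-4-methylfuran-2(5H)-one (target)
Conditions: HF·pyridine, pyridine, THF, 0 °C → rt
Reagents that add atoms: none
Why: Buffered fluoride cleaves both triethylsilyl ethers; these conditions are neither basic enough to epimerise C5′ nor acidic enough to ionise the allylic alcohol or isomerise the exocyclic alkene.

## Compound list

1 | prop-2-yn-1-ol | C#CCO | starting material
2 | tert-butyldimethyl(prop-2-yn-1-yloxy)silane | C#CCO[Si](C)(C)C(C)(C)C | intermediate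
3 | 4-(tert-butyldimethylsilyloxy)but-2-ynoic acid | OC(=O)C#CCO[Si](C)(C)C(C)(C)C | intermediate
4 | 2,6-dimethylcyclohexan-1-one (cis/trans mixture) | CC1CCCC(C)C1=O | starting material
5 | (2,6-dimethylcyclohex-1-en-1-yl)oxytrimethylsilane (racemic) | CC1CCCC(C)=C1O[Si](C)(C)C | intermediate
6 | (2S)-2-(hydroxymethyl)-2,6-dimethylcyclohexan-1-one (C6 epimers) | O=C1C(C)CCC[C@@]1(C)CO | intermediate
7 | (2S)-2-[(tert-butyldimethylsilyloxy)methyl]-2,6-dimethylcyclohexan-1-one (C6 epimers) | O=C1C(C)CCC[C@@]1(C)CO[Si](C)(C)C(C)(C)C | intermediate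
8 | (6S)-6-[(tert-butyldimethylsilyloxy)methyl]-2,6-dimethylcyclohex-1-en-1-yl trifluoromethanesulfonate | CC1=C(OS(=O)(=O)C(F)(F)F)[C@](C)(CO[Si](C)(C)C(C)(C)C)CCC1 | intermediate
9 | tributyl(vinyl)stannane | C=C[Sn](CCCC)(CCCC)CCCC | starting material
10 | tert-butyl{[(1R)-1,3-dimethyl-2-vinylcyclohex-2-en-1-yl]methoxy}dimethylsilane | C=CC1=C(C)CCC[C@@]1(C)CO[Si](C)(C)C(C)(C)C | intermediate
11 | [(1R)-1,3-dimethyl-2-vinylcyclohex-2-en-1-yl]methanol | C=CC1=C(C)CCC[C@@]1(C)CO | intermediate
12 | [(1R)-1,3-dimethyl-2-vinylcyclohex-2-en-1-yl]methyl 4-(tert-butyldimethylsilyloxy)but-2-ynoate | C=CC1=C(C)CCC[C@@]1(C)COC(=O)C#CCO[Si](C)(C)C(C)(C)C | intermediate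
13 | (4R,10S)-17-(tert-butyldimethylsilyloxy)-12,13,14,15,16-pentanorlabda-5,8-dien-11,18-olide (bridged lactone) | CC(C)(C)[Si](C)(C)OCC1=C2C(=O)OC[C@]3(C)CCC[C@@]2(C)C3=CC1 | intermediate
14 | (4R,10S)-17-hydroxy-12,13,14,15,16-pentanorlabda-5,8-dien-11,18-olide (not isolated) | OCC1=C2C(=O)OC[C@]3(C)CCC[C@@]2(C)C3=CC1 | intermediate
15 | (4R,10S)-18-hydroxy-12,13,14,15,16-pentanorlabda-5,8-dien-11,17-olide | O=C1OCC2=C1[C@@]3(C)CCC[C@@](C)(CO)C3=CC2 | intermediate
16 | (4R,5R,6S,10S)-6α,18-dihydroxy-12,13,14,15,16-pentanorlabd-8-en-11,17-olide | O=C1OCC2=C1[C@@]3(C)CCC[C@@](C)(CO)[C@@H]3[C@@H](O)C2 | intermediate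
17 | 6α,18-bis(triethylsilyloxy)-12,13,14,15,16-pentanorlabd-8-en-11,17-olide | O=C1OCC2=C1[C@@]3(C)CCC[C@@](C)(CO[Si](CC)(CC)CC)[C@@H]3[C@@H](O[Si](CC)(CC)CC)C2 | intermediate
18 | 6α,18-bis(triethylsilyloxy)-11,17-epoxy-12,13,14,15,16-pentanorlabd-8-en-11-ol (lactol, anomeric mixture) | OC1OCC2=C1[C@@]3(C)CCC[C@@](C)(CO[Si](CC)(CC)CC)[C@@H]3[C@@H](O[Si](CC)(CC)CC)C2 | intermediate
19 | 6α,18-bis(triethylsilyloxy)-13,14,15,16-tetranorlabda-8,11-dien-17-ol | C=CC1=C(CO)C[C@H](O[Si](CC)(CC)CC)[C@H]2[C@](C)(CO[Si](CC)(CC)CC)CCC[C@]12C | intermediate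
20 | methyl 3-oxobutanoate (methyl acetoacetate) | CC(=O)CC(=O)OC | starting material
21 | methyl (2E)-3-(trifluoromethanesulfonyloxy)but-2-enoate | C/C(OS(=O)(=O)C(F)(F)F)=C\C(=O)OC | intermediate
22 | 12-(9-borabicyclo[3.3.1]nonan-9-yl)-6α,18-bis(triethylsilyloxy)-13,14,15,16-tetranorlabd-8-en-17-yl 9-BBN borinate (not isolated) | C(CC1=C(COB2C3CCCC2CCC3)C[C@H](O[Si](CC)(CC)CC)[C@H]4[C@](C)(CO[Si](CC)(CC)CC)CCC[C@]14C)B5C6CCCC5CCC6 | intermediate
23 | methyl (13E)-17-hydroxy-6α,18-bis(triethylsilyloxy)labda-8,13-dien-15-oate | COC(=O)/C=C(\C)CCC1=C(CO)C[C@H](O[Si](CC)(CC)CC)[C@H]2[C@](C)(CO[Si](CC)(CC)CC)CCC[C@]12C | intermediate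
24 | methyl (13E)-17-(methoxycarbonyloxy)-6α,18-bis(triethylsilyloxy)labda-8,13-dien-15-oate | COC(=O)/C=C(\C)CCC1=C(COC(=O)OC)C[C@H](O[Si](CC)(CC)CC)[C@H]2[C@](C)(CO[Si](CC)(CC)CC)CCC[C@]12C | intermediate
25 | methyl (13E)-6α,18-bis(triethylsilyloxy)labda-8(17),13-dien-15-oate | C=C1C[C@H](O[Si](CC)(CC)CC)[C@H]2[C@](C)(CO[Si](CC)(CC)CC)CCC[C@]2(C)[C@H]1CC/C(C)=C/C(=O)OC | intermediate
26 | (13E)-6α,18-bis(triethylsilyloxy)labda-8(17),13-dien-15-ol | C=C1C[C@H](O[Si](CC)(CC)CC)[C@H]2[C@](C)(CO[Si](CC)(CC)CC)CCC[C@]2(C)[C@H]1CC/C(C)=C/CO | intermediate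
27 | (13E)-6α,18-bis(triethylsilyloxy)labda-8(17),13-dien-15-al | C=C1C[C@H](O[Si](CC)(CC)CC)[C@H]2[C@](C)(CO[Si](CC)(CC)CC)CCC[C@]2(C)[C@H]1CC/C(C)=C/C=O | intermediate
28 | 4-methylfuran-2(5H)-one | CC1=CC(=O)OC1 | starting material
29 | trimethyl[(4-methylfuran-2-yl)oxy]silane | Cc1coc(O[Si](C)(C)C)c1 | intermediate
30 | 6,18-bis(triethylsilyl) 15-trimethylsilyl ether of the target (not isolated) | C=C1C[C@H](O[Si](CC)(CC)CC)[C@H]2[C@](C)(CO[Si](CC)(CC)CC)CCC[C@]2(C)[C@H]1CC/C(C)=C/[C@H](O[Si](C)(C)C)[C@H]1OC(=O)C=C1C | intermediate
31 | 6,18-bis(triethylsilyl) ether of the target | C=C1C[C@H](O[Si](CC)(CC)CC)[C@H]2[C@](C)(CO[Si](CC)(CC)CC)CCC[C@]2(C)[C@H]1CC/C(C)=C/[C@H](O)[C@H]1OC(=O)C=C1C | intermediate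
32 | (5S)-5-[(1S,2E)-1-hydroxy-5-[(1S,4S,4aR,5R,8aR)-4-hydroxy-5-(hydroxymethyl)-5,8a-dimethyl-2-methylidenedecahydronaphthalen-1-yl]-3-methylpent-2-en-1-yl]-4-methylfuran-2(5H)-one | C=C1C[C@H](O)[C@H]2[C@](C)(CO)CCC[C@]2(C)[C@H]1CC/C(C)=C/[C@H](O)[C@H]1OC(=O)C=C1C | target

## Step count and least certain steps

Total: 24 steps. Longest linear sequence: 20 steps from 4 (steps 3–15, 17–21, 23, 24).

**Step 10 (key step).** The cycloaddition may be outrun by [1,5]-hydrogen shift in the cisoid diene or by decomposition of the ynoate: C10 is fully substituted, the ester must leave its preferred s-trans conformation, and the adduct holds two bridgehead alkenes. Fallback from 10, using known chemistry: intermolecular Diels–Alder reaction with dimethyl acetylenedicarboxylate (neat or xylene, 110–140 °C), as is established for 1,3,3-trimethyl-2-vinylcyclohexene dienes, would give the dimethyl 18-silyloxy-pentanorlabda-5,8-diene-11,17-dioate F1 together with its C10 epimer, to be separated. i-Bu2AlH at −78 °C should reduce the less hindered C8 ester, and the resulting alcohol lactonises onto the C9 ester to give the 18-O-silyl butenolide F2; Bu4NF then returns the route to 15. The cost is that the face of C10 is no longer enforced by a tether, so the wanted epimer may be the minor one.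

**Step 4.** Enantioselection may be insufficient, or mismatched for one enantiomer of the racemic enol ether, because the catalyst was developed mainly on aryl ketone enolates. Fallback from 5: uncatalysed-in-chirality hydroxymethylation (aq. HCHO, Yb(OTf)3, THF/H2O) to the racemic ketol F3, then kinetic resolution by lipase-catalysed acetylation (Burkholderia cepacia lipase, vinyl acetate, t-BuOMe). The (2R)-alcohol is removed as the acetate F4 and the unreacted (2S)-alcohol is 6, where the route resumes.

**Step 12.** Borane may reduce the butenolide carbonyl while the hindered trisubstituted alkene reacts slowly, or α-face selectivity may be incomplete. Fallback from 13: methanolysis of the strained lactone (NaOMe, MeOH, 0 °C) to the 17-silyloxy-18-hydroxy methyl ester F5, in which the acyclic hindered ester is far less prone to borane reduction. The same hydroboration–oxidation gives the 6α,18-diol ester F6, and Bu4NF/AcOH then frees O17, which lactonises onto the ester and returns the route to 16.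

**Step 19.** Hydride may go to the primary terminus C17 (retaining the ring alkene), approach the β face of C9, or ionisation of the hindered tetrasubstituted allylic carbonate may be sluggish. Fallback from 23, without a metal: Myers reductive transposition with 2-nitrobenzenesulfonylhydrazide, PPh3 and diethyl azodicarboxylate (THF, −30 °C → rt). Mitsunobu displacement gives the N-allyl sulfonylhydrazine F7, which loses sulfinic acid to the allylic diazene F8. Its retro-ene loss of N2 can deliver hydrogen only to C9 and should do so from the less hindered α face, returning the route to 25.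

**Step 23.** The addition may give the erythro adduct or poor face selectivity at the aldehyde: the decalin offers no bias, the catalyst has been used mainly with simple aldehydes and unsubstituted silyloxyfuran, and the 4-methyl group sits beside the bond-forming carbon. Fallback from 27, with auxiliary control:
- Evans syn-aldol with (R)-4-benzyl-3-[(4-methoxybenzyloxy)acetyl]oxazolidin-2-one (Bu2BOTf, Et3N, CH2Cl2, −78 → 0 °C) to the syn-aldol imide F9.
- Transamidation (MeONHMe·HCl, Me3Al) to the Weinreb amide F10, then Et3SiOTf/2,6-lutidine to its 15-O-triethylsilyl ether F11.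
- MeMgBr to the methyl ketone F12, then DDQ to the α-hydroxy ketone F13.
- Ketenylidenetriphenylphosphorane (toluene, 80 °C), which acylates the hydroxyl and closes the ring by intramolecular Wittig reaction to the tris(triethylsilyl) butenolide F14.
- HF·pyridine, as in step 24, returns the route at target 32.

## Further compounds

F1 | step 10 | dimethyl (4R,10S)-18-(tert-butyldimethylsilyloxy)-12,13,14,15,16-pentanorlabda-5,8-diene-11,17-dioate | COC(=O)C1=C(C(=O)OC)[C@@]2(C)CCC[C@@](C)(CO[Si](C)(C)C(C)(C)C)C2=CC1
F2 | step 10 | (4R,10S)-18-(tert-butyldimethylsilyloxy)-12,13,14,15,16-pentanorlabda-5,8-dien-11,17-olide | O=C1OCC2=C1[C@@]3(C)CCC[C@@](C)(CO[Si](C)(C)C(C)(C)C)C3=CC2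
F3 | step 4 | 2-(hydroxymethyl)-2,6-dimethylcyclohexan-1-one (racemic) | CC1CCCC(C)(CO)C1=O
F4 | step 4 | [(1R)-1,3-dimethyl-2-oxocyclohexyl]methyl acetate | O=C1C(C)CCC[C@]1(C)COC(C)=O
F5 | step 12 | methyl (4R,10S)-17-(tert-butyldimethylsilyloxy)-18-hydroxy-12,13,14,15,16-pentanorlabda-5,8-dien-11-oate | COC(=O)C1=C(CO[Si](C)(C)C(C)(C)C)CC=C2[C@](C)(CO)CCC[C@]12C
F6 | step 12 | methyl 17-(tert-butyldimethylsilyloxy)-6α,18-dihydroxy-12,13,14,15,16-pentanorlabd-8-en-11-oate | COC(=O)C1=C(CO[Si](C)(C)C(C)(C)C)C[C@H](O)[C@H]2[C@](C)(CO)CCC[C@]12C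
F7 | step 19 | methyl (13E)-17-[1-(2-nitrobenzenesulfonyl)hydrazinyl]-6α,18-bis(triethylsilyloxy)labda-8,13-dien-15-oate | COC(=O)/C=C(\C)CCC1=C(CN(N)S(=O)(=O)c3ccccc3[N+](=O)[O-])C[C@H](O[Si](CC)(CC)CC)[C@H]2[C@](C)(CO[Si](CC)(CC)CC)CCC[C@]12C
F8 | step 19 | methyl (13E)-17-diazenyl-6α,18-bis(triethylsilyloxy)labda-8,13-dien-15-oate | COC(=O)/C=C(\C)CCC1=C(CN=N)C[C@H](O[Si](CC)(CC)CC)[C@H]2[C@](C)(CO[Si](CC)(CC)CC)CCC[C@]12C
F9 | step 23 | syn-aldol imide: (4R)-4-benzyl-3-acyloxazolidin-2-one carrying the (15S)-hydroxy and 4-methoxybenzyloxy groups on the bis(triethylsilyl) labdadiene chain | C=C1C[C@H](O[Si](CC)(CC)CC)[C@H]2[C@](C)(CO[Si](CC)(CC)CC)CCC[C@]2(C)[C@H]1CC/C(C)=C/[C@H](O)[C@@H](OCc1ccc(OC)cc1)C(=O)N1[C@H](Cc2ccccc2)COC1=O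
F10 | step 23 | corresponding N-methoxy-N-methyl amide | C=C1C[C@H](O[Si](CC)(CC)CC)[C@H]2[C@](C)(CO[Si](CC)(CC)CC)CCC[C@]2(C)[C@H]1CC/C(C)=C/[C@H](O)[C@@H](OCc1ccc(OC)cc1)C(=O)N(C)OC
F11 | step 23 | 15-O-triethylsilyl ether of the N-methoxy-N-methyl amide | C=C1C[C@H](O[Si](CC)(CC)CC)[C@H]2[C@](C)(CO[Si](CC)(CC)CC)CCC[C@]2(C)[C@H]1CC/C(C)=C/[C@H](O[Si](CC)(CC)CC)[C@@H](OCc1ccc(OC)cc1)C(=O)N(C)OC
F12 | step 23 | methyl ketone with 4-methoxybenzyloxy group on the adjacent carbon and 15-O-triethylsilyl ether | C=C1C[C@H](O[Si](CC)(CC)CC)[C@H]2[C@](C)(CO[Si](CC)(CC)CC)CCC[C@]2(C)[C@H]1CC/C(C)=C/[C@H](O[Si](CC)(CC)CC)[C@@H](OCc1ccc(OC)cc1)C(C)=O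
F13 | step 23 | α-hydroxy methyl ketone with 15-O-triethylsilyl ether | C=C1C[C@H](O[Si](CC)(CC)CC)[C@H]2[C@](C)(CO[Si](CC)(CC)CC)CCC[C@]2(C)[C@H]1CC/C(C)=C/[C@H](O[Si](CC)(CC)CC)[C@@H](O)C(C)=O
F14 | step 23 | 6,15,18-tris(triethylsilyl) ether of the target | C=C1C[C@H](O[Si](CC)(CC)CC)[C@H]2[C@](C)(CO[Si](CC)(CC)CC)CCC[C@]2(C)[C@H]1CC/C(C)=C/[C@H](O[Si](CC)(CC)CC)[C@H]1OC(=O)C=C1C
A1 | alternative 1 | larixol, (13S)-labda-8(17),14-diene-6α,13-diol | C=C1C[C@H](O)[C@H]2C(C)(C)CCC[C@]2(C)[C@H]1CC[C@](C)(O)C=C
A2 | alternative 1 | 6α-(diethylsilyloxy)-14,15,17-trinorlabdane-8,13-dione bis(ethylene ketal) | C13(OCCO3)C[C@H](O[SiH](CC)CC)[C@H]2C(C)(C)CCC[C@]2(C)[C@H]1CCC1(C)OCCO1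
A3 | alternative 1 | oxasilinane bridging O6 and C18 of the same bis-ketal | C13(OCCO3)C[C@H](O[Si](CC)(CC)C4)[C@H]2[C@@]4(C)CCC[C@]2(C)[C@H]1CCC1(C)OCCO1
A4 | alternative 2 | 6α,18-bis(tert-butyldimethylsilyloxy)-15,16-dinorlabd-8(17)-en-13-yne | C=C1C[C@H](O[Si](C)(C)C(C)(C)C)[C@H]2[C@](C)(CO[Si](C)(C)C(C)(C)C)CCC[C@]2(C)[C@H]1CCC#C
A5 | alternative 2 | (2S)-2-(4-methoxybenzyloxy)-3-methylbut-3-enal | O=C[C@@H](OCc1ccc(OC)cc1)C(C)=C
A6 | alternative 2 | (13E)-allylic alcohol with 15-hydroxyl, adjacent 4-methoxybenzyl ether and isopropenyl group | C=C1C[C@H](O[Si](C)(C)C(C)(C)C)[C@H]2[C@](C)(CO[Si](C)(C)C(C)(C)C)CCC[C@]2(C)[C@H]1CC/C(C)=C/[C@H](O)[C@@H](OCc1ccc(OC)cc1)C(C)=C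
A7 | alternative 3 | (2E,7R,8Z)-9-(tert-butyldimethylsilyloxy)-7-[(tert-butyldimethylsilyloxy)methyl]-3,7-dimethyldodeca-2,8,10,11-tetraenal | O=C/C=C(\C)CCC[C@@](C)(CO[Si](C)(C)C(C)(C)C)/C=C(\O[Si](C)(C)C(C)(C)C)C=C=C
A8 | alternative 3 | trans-decalin 9β-carbaldehyde with 8(17)-methylene and C6 silyl dienol ether | C=C1C=C(O[Si](C)(C)C(C)(C)C)[C@H]2[C@](C)(CO[Si](C)(C)C(C)(C)C)CCC[C@]2(C)[C@H]1C=O
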